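## Retrosynthetic overview

1. Target 18 ⇐ NaBH4 reduction of ketone 17 (sets C4 of ring F) ⇐ global O‑debenzylation of 16. Rings A/C/B are the upper flavan unit, D/F/E the lower unit.
2. Ring F of 16: the O1–C2 and C3–OH bonds are made together by an enantioselective oxidative oxa‑Michael cyclisation of 2'‑hydroxychalcone 15 (new C–O‑forming key step). 15 ⇐ aldehyde 14 + acetophenone 4 (aldol).
3. Ring C: C3–OH and C4–H come from hydroboration of the (2S)‑4‑aryl‑2H‑chromene 10. The O1–C2 bond of 10 comes from a chiral‑acid‑catalysed dehydrative allylic etherification of carbinol 9 (second C–O ring closure).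
4. Carbon skeleton: 9 ⇐ aryl cerium reagent from bromo acetal 3 + chalcone 5; 5 ⇐ 4 + 1; 3 ⇐ 1. Compounds 1 and 4 are inexpensive catalogue chemicals.
5. Ring order: ring C first (steps 5–6), ring F last (step 9); rings A, B, D, E are bought in 1 and 4.

Assumption: the sense of induction of the chiral catalyst of step 9 is taken from the closest models and is confirmed by a trial run on chalcone 5, while that of the step 5 catalyst is to be established by a trial run on this chalcone's carbinol; the antipode (or pseudoenantiomer) that gives the stated configuration is used.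

## Route

Step 1
Reactants: 1 3,4,5-tris(benzyloxy)benzaldehyde
Product: 2 2-bromo-3,4,5-tris(benzyloxy)benzaldehyde
Conditions: N-bromosuccinimide (1.05 equiv), MeCN, rt, dark
Reagents that add atoms: N-bromosuccinimide, O=C1CCC(=O)N1Br
Why: Electrophilic aromatic bromination; the two equivalent free positions of the trialkoxy ring are far more electron-rich than the benzyl rings, so mono-bromination ortho to the formyl group is clean.

Step 2
Reactants: 2 2-bromo-3,4,5-tris(benzyloxy)benzaldehyde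
Product: 3 2-[2-bromo-3,4,5-tris(benzyloxy)phenyl]-1,3-dioxolane
Conditions: ethylene glycol, p-toluenesulfonic acid (cat.), toluene, reflux, Dean–Stark
Reagents that add atoms: ethylene glycol, OCCO
Why: Acid-catalysed acetalisation with azeotropic removal of water masks the aldehyde for the lithiation and hydroboration steps.

Step 3
Reactants: 4 1-[4-(benzyloxy)-2-hydroxyphenyl]ethan-1-one; 1 3,4,5-tris(benzyloxy)benzaldehyde
Product: 5 (E)-1-[4-(benzyloxy)-2-hydroxyphenyl]-3-[3,4,5-tris(benzyloxy)phenyl]prop-2-en-1-one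
Conditions: KOH (50% aq.), EtOH/THF, rt
Reagents that add atoms: none
Why: Claisen–Schmidt aldol condensation; E1cB dehydration gives the E-enone.

Step 4
Reactants: 3 2-[2-bromo-3,4,5-tris(benzyloxy)phenyl]-1,3-dioxolane; 5 (E)-1-[4-(benzyloxy)-2-hydroxyphenyl]-3-[3,4,5-tris(benzyloxy)phenyl]prop-2-en-1-one
Product: 9 (E)-1-[4-(benzyloxy)-2-hydroxyphenyl]-1-[2,3,4-tris(benzyloxy)-6-(1,3-dioxolan-2-yl)phenyl]-3-[3,4,5-tris(benzyloxy)phenyl]prop-2-en-1-ol (racemic), via aryllithium 6 (not isolated), via arylcerium dichloride 7 (not isolated), via lithium phenolate 8 (not isolated)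
Conditions: 3, n-BuLi, THF, −78 °C; CeCl3 (anhydrous), −78 °C; then 5 pre-treated with LiN(SiMe3)2 (THF, −78 °C), −78 → −40 °C; pH 7 buffer, base-washed glassware
Reagents that add atoms: none
Why: Bromine–lithium exchange, transmetalation to cerium and 1,2-addition, the weakly basic oxophilic aryl cerium reagent attacking the carbonyl rather than the β-carbon of the chelated phenolate; the carbinol centre is racemic and is erased in step 5.

Step 5
Reactants: 9 (E)-1-[4-(benzyloxy)-2-hydroxyphenyl]-1-[2,3,4-tris(benzyloxy)-6-(1,3-dioxolan-2-yl)phenyl]-3-[3,4,5-tris(benzyloxy)phenyl]prop-2-en-1-ol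
Product: 10 (2S)-7-(benzyloxy)-4-[2,3,4-tris(benzyloxy)-6-(1,3-dioxolan-2-yl)phenyl]-2-[3,4,5-tris(benzyloxy)phenyl]-2H-chromene
Conditions: chiral N-triflyl phosphoramide of 3,3'-bis(2,4,6-triisopropylphenyl)-5,5',6,6',7,7',8,8'-octahydro-1,1'-bi-2-naphthol, (ArO)2P(O)NHSO2CF3 (5 mol %, enantiomer chosen for the 2S configuration of 10), toluene, 4 Å molecular sieves, −78 °C, dark; Et3N quench
Reagents that add atoms: none
Why: Chiral Brønsted acid-catalysed dehydrative intramolecular allylic etherification (SN1-type allylic substitution through a chiral contact ion pair, a known route to 2,4-diaryl-2H-chromenes), in which the triarylallyl cation is paired with the phosphoramide anion and the phenol closes the O1–C2 bond on one face, setting C2 as S.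

Step 6
Reactants: 10 (2S)-7-(benzyloxy)-4-[2,3,4-tris(benzyloxy)-6-(1,3-dioxolan-2-yl)phenyl]-2-[3,4,5-tris(benzyloxy)phenyl]-2H-chromene
Product: 12 (2R,3S,4S)-7-(benzyloxy)-4-[2,3,4-tris(benzyloxy)-6-(1,3-dioxolan-2-yl)phenyl]-2-[3,4,5-tris(benzyloxy)phenyl]-3,4-dihydro-2H-chromen-3-ol, via alkylborane 11 (not isolated)
Conditions: BH3·THF, THF, 0 °C → rt; then NaOH, H2O2, 0 °C → rt
Reagents that add atoms: hydrogen peroxide, OO
Why: Hydroboration–oxidation, boron adding to the less substituted C3 and hydrogen to C4 in syn fashion on the face opposite the C2 aryl group, so that after oxidation with retention the C3 hydroxyl is trans to both aryl groups (2,3-trans-3,4-trans; C3 S, C4 S).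

Step 7
Reactants: 12 (2R,3S,4S)-7-(benzyloxy)-4-[2,3,4-tris(benzyloxy)-6-(1,3-dioxolan-2-yl)phenyl]-2-[3,4,5-tris(benzyloxy)phenyl]-3,4-dihydro-2H-chromen-3-ol
Product: 14 3,4,5-tris(benzyloxy)-2-{(2R,3S,4S)-3,7-bis(benzyloxy)-2-[3,4,5-tris(benzyloxy)phenyl]-3,4-dihydro-2H-chromen-4-yl}benzaldehyde, via benzyl ether acetal 13 (not isolated)
Conditions: NaH, BnBr, Bu4NI (cat.), DMF, 0 °C → rt; then 2 M HCl, THF, rt
Reagents that add atoms: benzyl bromide, BrCc1ccccc1; water, O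
Why: Williamson etherification caps the C3 hydroxyl (which would otherwise add to the neighbouring aldehyde and later to the enone to give isochromans), and acid hydrolysis of the dioxolane then frees the aldehyde without touching a stereocentre.

Step 8
Reactants: 14 3,4,5-tris(benzyloxy)-2-{(2R,3S,4S)-3,7-bis(benzyloxy)-2-[3,4,5-tris(benzyloxy)phenyl]-3,4-dihydro-2H-chromen-4-yl}benzaldehyde; 4 1-[4-(benzyloxy)-2-hydroxyphenyl]ethan-1-one
Product: 15 (E)-1-[4-(benzyloxy)-2-hydroxyphenyl]-3-[3,4,5-tris(benzyloxy)-2-{(2R,3S,4S)-3,7-bis(benzyloxy)-2-[3,4,5-tris(benzyloxy)phenyl]-3,4-dihydro-2H-chromen-4-yl}phenyl]prop-2-en-1-one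
Conditions: KOH (50% aq.), EtOH/THF, 40 °C
Reagents that add atoms: none
Why: Claisen–Schmidt aldol condensation gives the E-2'-hydroxychalcone; the benzylic ether and triarylmethine C–H bonds of the upper unit are not acidic enough to epimerise.

Step 9
Reactants: 15 (E)-1-[4-(benzyloxy)-2-hydroxyphenyl]-3-[3,4,5-tris(benzyloxy)-2-{(2R,3S,4S)-3,7-bis(benzyloxy)-2-[3,4,5-tris(benzyloxy)phenyl]-3,4-dihydro-2H-chromen-4-yl}phenyl]prop-2-en-1-one
Product: 16 (2R,3R)-7-(benzyloxy)-3-hydroxy-2-[3,4,5-tris(benzyloxy)-2-{(2R,3S,4S)-3,7-bis(benzyloxy)-2-[3,4,5-tris(benzyloxy)phenyl]-3,4-dihydro-2H-chromen-4-yl}phenyl]-2,3-dihydro-4H-chromen-4-one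
Conditions: N-[3,5-bis(trifluoromethyl)benzyl]-9-deoxy-9-epi-9-{3-[3,5-bis(trifluoromethyl)phenyl]ureido}cinchonidinium bromide (10 mol %), cumene hydroperoxide (1.5 equiv), K2CO3 (20 mol %), toluene, −20 °C
Reagents that add atoms: cumene hydroperoxide, CC(C)(OO)c1ccccc1
Why: Proposed new method: a catalytic enantioselective Algar–Flynn–Oyamada-type oxa-Michael/α-hydroxylation cascade, in which the chiral ammonium pairs with the chalcone phenolate while its urea binds the enone carbonyl (replacing the internal O–H···O=C bond and turning the phenolate oxygen toward the β-carbon), 6-endo-trig C–O bond formation inside this ion pair sets C2 (R), and the flavanone enolate so formed is hydroxylated at C3 by the hydroperoxide (attack on the O–O σ* orbital) on the face opposite the C2 aryl group before retro-Michael opening can racemise it, giving the trans-(2R,3R) dihydroflavonol while the released cumyloxide regenerates the phenolate; the closest known chemistry is the racemic Algar–Flynn–Oyamada oxidation with alkaline H2O2, phase-transfer-catalysed enantioselective α-hydroxylation of ketone enolates with hydroperoxides, and ammonium/urea-catalysed enantioselective oxa-Michael cyclisations, whose merger into one enantioselective ring-forming step has not been described.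

Step 10
Reactants: 16 (2R,3R)-7-(benzyloxy)-3-hydroxy-2-[3,4,5-tris(benzyloxy)-2-{(2R,3S,4S)-3,7-bis(benzyloxy)-2-[3,4,5-tris(benzyloxy)phenyl]-3,4-dihydro-2H-chromen-4-yl}phenyl]-2,3-dihydro-4H-chromen-4-one
Product: 17 (2R,3R)-3,7-dihydroxy-2-{2-[(2R,3S,4S)-3,7-dihydroxy-2-(3,4,5-trihydroxyphenyl)-3,4-dihydro-2H-chromen-4-yl]-3,4,5-trihydroxyphenyl}-2,3-dihydro-4H-chromen-4-one
Conditions: H2 (1 atm), Pd(OH)2/C, THF/MeOH, rt, then filtration under N2
Reagents that add atoms: none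
Why: Catalytic hydrogenolysis removes all nine O-benzyl groups under neutral conditions that leave the ring F aryl ketone intact, and doing this at the ketone stage avoids hydrogenolysis of the benzylic C4 hydroxyl that a flavan-3,4-diol would suffer.

Step 11
Reactants: 17 (2R,3R)-3,7-dihydroxy-2-{2-[(2R,3S,4S)-3,7-dihydroxy-2-(3,4,5-trihydroxyphenyl)-3,4-dihydro-2H-chromen-4-yl]-3,4,5-trihydroxyphenyl}-2,3-dihydro-4H-chromen-4-one
Product: 18 (2R,3S,4R)-2-{2-[(2R,3S,4S)-3,7-dihydroxy-2-(3,4,5-trihydroxyphenyl)-3,4-dihydro-2H-chromen-4-yl]-3,4,5-trihydroxyphenyl}-3,4-dihydro-2H-chromene-3,4,7-triol (CNP0205451.4)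
Conditions: NaBH4, EtOH, 0 °C → rt; AcOH to pH 6; Sephadex LH-20 (EtOH)
Reagents that add atoms: none
Why: Borohydride reduction of the dihydroflavonol carbonyl, the small hydride attacking axially to give the equatorial C4 hydroxyl trans to the C3 hydroxyl (4R), as is established for the reduction of free-phenolic 2,3-trans-dihydroflavonols to 2,3-trans-3,4-trans-flavan-3,4-diols.

## Compound list

1 | 3,4,5-tris(benzyloxy)benzaldehyde | O=Cc1cc(OCc2ccccc2)c(OCc2ccccc2)c(OCc2ccccc2)c1 | starting material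
2 | 2-bromo-3,4,5-tris(benzyloxy)benzaldehyde | O=Cc1cc(OCc2ccccc2)c(OCc2ccccc2)c(OCc2ccccc2)c1Br | intermediate
3 | 2-[2-bromo-3,4,5-tris(benzyloxy)phenyl]-1,3-dioxolane | Brc1c(C2OCCO2)cc(OCc2ccccc2)c(OCc2ccccc2)c1OCc1ccccc1 | intermediate
4 | 1-[4-(benzyloxy)-2-hydroxyphenyl]ethan-1-one | CC(=O)c1ccc(OCc2ccccc2)cc1O | starting material
5 | (E)-1-[4-(benzyloxy)-2-hydroxyphenyl]-3-[3,4,5-tris(benzyloxy)phenyl]prop-2-en-1-one | O=C(/C=C/c1cc(OCc2ccccc2)c(OCc2ccccc2)c(OCc2ccccc2)c1)c1ccc(OCc2ccccc2)cc1O | intermediate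
6 | [2,3,4-tris(benzyloxy)-6-(1,3-dioxolan-2-yl)phenyl]lithium | [Li]c1c(C2OCCO2)cc(OCc2ccccc2)c(OCc2ccccc2)c1OCc1ccccc1 | intermediate (not isolated)
7 | dichloro[2,3,4-tris(benzyloxy)-6-(1,3-dioxolan-2-yl)phenyl]cerium | Cl[Ce](Cl)c1c(C2OCCO2)cc(OCc2ccccc2)c(OCc2ccccc2)c1OCc1ccccc1 | intermediate (not isolated)
8 | lithium 5-(benzyloxy)-2-{(E)-3-[3,4,5-tris(benzyloxy)phenyl]prop-2-enoyl}phenolate | [Li+].[O-]c1cc(OCc2ccccc2)ccc1C(=O)/C=C/c1cc(OCc2ccccc2)c(OCc2ccccc2)c(OCc2ccccc2)c1 | intermediate (not isolated)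
9 | (E)-1-[4-(benzyloxy)-2-hydroxyphenyl]-1-[2,3,4-tris(benzyloxy)-6-(1,3-dioxolan-2-yl)phenyl]-3-[3,4,5-tris(benzyloxy)phenyl]prop-2-en-1-ol (racemic) | OC(/C=C/c1cc(OCc2ccccc2)c(OCc2ccccc2)c(OCc2ccccc2)c1)(c1ccc(OCc2ccccc2)cc1O)c1c(C2OCCO2)cc(OCc2ccccc2)c(OCc2ccccc2)c1OCc1ccccc1 | intermediate
10 | (2S)-7-(benzyloxy)-4-[2,3,4-tris(benzyloxy)-6-(1,3-dioxolan-2-yl)phenyl]-2-[3,4,5-tris(benzyloxy)phenyl]-2H-chromene | c1ccccc1COc1ccc2c(c1)O[C@H](c1cc(OCc3ccccc3)c(OCc3ccccc3)c(OCc3ccccc3)c1)C=C2c1c(C2OCCO2)cc(OCc2ccccc2)c(OCc2ccccc2)c1OCc1ccccc1 | intermediate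
11 | C3-boryl adduct of 10 (boron trans to the C2 aryl group, hydrogen at C4 on the same face as boron) | c1ccccc1COc1ccc2c(c1)O[C@H](c1cc(OCc3ccccc3)c(OCc3ccccc3)c(OCc3ccccc3)c1)[C@@H](B)[C@@H]2c1c(C2OCCO2)cc(OCc2ccccc2)c(OCc2ccccc2)c1OCc1ccccc1 | intermediate (not isolated)
12 | (2R,3S,4S)-7-(benzyloxy)-4-[2,3,4-tris(benzyloxy)-6-(1,3-dioxolan-2-yl)phenyl]-2-[3,4,5-tris(benzyloxy)phenyl]-3,4-dihydro-2H-chromen-3-ol | c1ccccc1COc1ccc2c(c1)O[C@H](c1cc(OCc3ccccc3)c(OCc3ccccc3)c(OCc3ccccc3)c1)[C@@H](O)[C@@H]2c1c(C2OCCO2)cc(OCc2ccccc2)c(OCc2ccccc2)c1OCc1ccccc1 | intermediate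
13 | (2R,3S,4S)-3,7-bis(benzyloxy)-4-[2,3,4-tris(benzyloxy)-6-(1,3-dioxolan-2-yl)phenyl]-2-[3,4,5-tris(benzyloxy)phenyl]-3,4-dihydro-2H-chromene | c1ccccc1COc1ccc2c(c1)O[C@H](c1cc(OCc3ccccc3)c(OCc3ccccc3)c(OCc3ccccc3)c1)[C@@H](OCc1ccccc1)[C@@H]2c1c(C2OCCO2)cc(OCc2ccccc2)c(OCc2ccccc2)c1OCc1ccccc1 | intermediate (not isolated)
14 | 3,4,5-tris(benzyloxy)-2-{(2R,3S,4S)-3,7-bis(benzyloxy)-2-[3,4,5-tris(benzyloxy)phenyl]-3,4-dihydro-2H-chromen-4-yl}benzaldehyde | c1ccccc1COc1ccc2c(c1)O[C@H](c1cc(OCc3ccccc3)c(OCc3ccccc3)c(OCc3ccccc3)c1)[C@@H](OCc1ccccc1)[C@@H]2c1c(C=O)cc(OCc2ccccc2)c(OCc2ccccc2)c1OCc1ccccc1 | intermediate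
15 | (E)-1-[4-(benzyloxy)-2-hydroxyphenyl]-3-[3,4,5-tris(benzyloxy)-2-{(2R,3S,4S)-3,7-bis(benzyloxy)-2-[3,4,5-tris(benzyloxy)phenyl]-3,4-dihydro-2H-chromen-4-yl}phenyl]prop-2-en-1-one | c1ccccc1COc1ccc2c(c1)O[C@H](c1cc(OCc3ccccc3)c(OCc3ccccc3)c(OCc3ccccc3)c1)[C@@H](OCc1ccccc1)[C@@H]2c1c(/C=C/C(=O)c2ccc(OCc3ccccc3)cc2O)cc(OCc2ccccc2)c(OCc2ccccc2)c1OCc1ccccc1 | intermediate
16 | (2R,3R)-7-(benzyloxy)-3-hydroxy-2-[3,4,5-tris(benzyloxy)-2-{(2R,3S,4S)-3,7-bis(benzyloxy)-2-[3,4,5-tris(benzyloxy)phenyl]-3,4-dihydro-2H-chromen-4-yl}phenyl]-2,3-dihydro-4H-chromen-4-one | c1ccccc1COc1ccc2c(c1)O[C@H](c1cc(OCc3ccccc3)c(OCc3ccccc3)c(OCc3ccccc3)c1)[C@@H](OCc1ccccc1)[C@@H]2c1c([C@H]2Oc3cc(OCc4ccccc4)ccc3C(=O)[C@@H]2O)cc(OCc2ccccc2)c(OCc2ccccc2)c1OCc1ccccc1 | intermediate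
17 | (2R,3R)-3,7-dihydroxy-2-{2-[(2R,3S,4S)-3,7-dihydroxy-2-(3,4,5-trihydroxyphenyl)-3,4-dihydro-2H-chromen-4-yl]-3,4,5-trihydroxyphenyl}-2,3-dihydro-4H-chromen-4-one | Oc1ccc2c(c1)O[C@H](c1cc(O)c(O)c(O)c1)[C@@H](O)[C@@H]2c1c([C@H]2Oc3cc(O)ccc3C(=O)[C@@H]2O)cc(O)c(O)c1O | intermediate
18 | (2R,3S,4R)-2-{2-[(2R,3S,4S)-3,7-dihydroxy-2-(3,4,5-trihydroxyphenyl)-3,4-dihydro-2H-chromen-4-yl]-3,4,5-trihydroxyphenyl}-3,4-dihydro-2H-chromene-3,4,7-triol | Oc1ccc2c(c1)O[C@H](c1cc(O)c(O)c(O)c1)[C@@H](O)[C@@H]2c1c([C@H]2Oc3cc(O)ccc3[C@@H](O)[C@@H]2O)cc(O)c(O)c1O | target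

## Step count and risks

Total steps: 11. Longest linear sequence: 10 steps (1 → 2 → 3 → 9 → 10 → 12 → 14 → 15 → 16 → 17 → 18); step 3 is the one-step side branch that supplies chalcone 5.

The three steps most likely to fail:

**Step 4 (aryl cerium 1,2-addition).** The aryl nucleophile carries two ortho substituents and the carbonyl of the phenolate is deactivated, so addition may be slow; carbinol 9 also ionises very easily. The fallback sets out from chalcone 5 and bromide 3 and returns at chromene 10, bypassing step 5. Chalcone 5 is cyclised with NaOAc in refluxing EtOH to racemic 7-(benzyloxy)-2-[3,4,5-tris(benzyloxy)phenyl]-2,3-dihydro-4H-chromen-4-one F1. Preparative chiral SFC of F1 gives the (2S)-flavanone F2. Triflic anhydride with 2,6-di-tert-butyl-4-methylpyridine (CH2Cl2, 0 °C) converts F2 into the (2S)-enol triflate F3 without passing through a ring-opening enolate. Bromide 3 is converted with n-BuLi and then 2-isopropoxy-4,4,5,5-tetramethyl-1,3,2-dioxaborolane into the aryl pinacol boronate F4. Suzuki–Miyaura coupling of F3 with F4 (Pd(OAc)2, 2-dicyclohexylphosphino-2',6'-dimethoxybiphenyl, K3PO4, toluene/H2O, 60 °C) gives 10.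

**Step 5 (asymmetric allylic etherification).** The ortho acetal can take part in the cation and the aryl group is very hindered, so the ion pair may be poorly organised and an uncatalysed racemic cyclisation can compete. The fallback sets out from carbinol 9 and returns at 10. Carbinol 9 is cyclised with achiral pyridinium p-toluenesulfonate (CH2Cl2, 0 °C) to the racemic chromene F5, and the (2S)-enantiomer 10 is collected by preparative chiral SFC; this replaces asymmetric catalysis by resolution.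

**Step 9 (the proposed new oxidative cyclisation).** Selectivity on a hindered, already chiral substrate is untested, and over-oxidation to the flavonol or Dakin-type cleavage may compete. The fallback uses known chemistry, sets out from aldehyde 14 and acetophenone 4, and returns at 16. Acetophenone 4 is protected with chloromethyl methyl ether and NaH to give 1-[4-(benzyloxy)-2-(methoxymethoxy)phenyl]ethan-1-one F6. Claisen–Schmidt condensation of F6 with 14 (KOH, EtOH/THF) gives the 2'-O-methoxymethyl chalcone F7. Juliá–Colonna epoxidation (poly-L-leucine, urea–H2O2, DBU, THF) gives the (αR,βS)-epoxy ketone F8. HCl in MeOH/THF (50 °C) removes the methoxymethyl group, and the freed phenol opens the epoxide at the benzylic carbon (6-endo, inversion) to give the trans-dihydroflavonol 16.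

Further compounds

F1 | step 4 | racemic 7-(benzyloxy)-2-[3,4,5-tris(benzyloxy)phenyl]-2,3-dihydro-4H-chromen-4-one | O=C1CC(c2cc(OCc3ccccc3)c(OCc3ccccc3)c(OCc3ccccc3)c2)Oc2cc(OCc3ccccc3)ccc21
F2 | step 4 | (2S)-7-(benzyloxy)-2-[3,4,5-tris(benzyloxy)phenyl]-2,3-dihydro-4H-chromen-4-one | O=C1C[C@@H](c2cc(OCc3ccccc3)c(OCc3ccccc3)c(OCc3ccccc3)c2)Oc2cc(OCc3ccccc3)ccc21
F3 | step 4 | (2S)-7-(benzyloxy)-2-[3,4,5-tris(benzyloxy)phenyl]-2H-chromen-4-yl trifluoromethanesulfonate | O=S(=O)(OC1=C[C@@H](c2cc(OCc3ccccc3)c(OCc3ccccc3)c(OCc3ccccc3)c2)Oc2cc(OCc3ccccc3)ccc21)C(F)(F)F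
F4 | step 4 | 2-[2,3,4-tris(benzyloxy)-6-(1,3-dioxolan-2-yl)phenyl]-4,4,5,5-tetramethyl-1,3,2-dioxaborolane | CC1(C)OB(OC1(C)C)c1c(C2OCCO2)cc(OCc2ccccc2)c(OCc2ccccc2)c1OCc1ccccc1
F5 | step 5 | racemic 7-(benzyloxy)-4-[2,3,4-tris(benzyloxy)-6-(1,3-dioxolan-2-yl)phenyl]-2-[3,4,5-tris(benzyloxy)phenyl]-2H-chromene | c1ccccc1COc1ccc2c(c1)OC(c1cc(OCc3ccccc3)c(OCc3ccccc3)c(OCc3ccccc3)c1)C=C2c1c(C2OCCO2)cc(OCc2ccccc2)c(OCc2ccccc2)c1OCc1ccccc1
F6 | step 9 | 1-[4-(benzyloxy)-2-(methoxymethoxy)phenyl]ethan-1-one | CC(=O)c1ccc(OCc2ccccc2)cc1OCOC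
F7 | step 9 | (E)-1-[4-(benzyloxy)-2-(methoxymethoxy)phenyl]-3-[3,4,5-tris(benzyloxy)-2-{(2R,3S,4S)-3,7-bis(benzyloxy)-2-[3,4,5-tris(benzyloxy)phenyl]-3,4-dihydro-2H-chromen-4-yl}phenyl]prop-2-en-1-one | c1ccccc1COc1ccc2c(c1)O[C@H](c1cc(OCc3ccccc3)c(OCc3ccccc3)c(OCc3ccccc3)c1)[C@@H](OCc1ccccc1)[C@@H]2c1c(/C=C/C(=O)c2ccc(OCc3ccccc3)cc2OCOC)cc(OCc2ccccc2)c(OCc2ccccc2)c1OCc1ccccc1
F8 | step 9 | [4-(benzyloxy)-2-(methoxymethoxy)phenyl]{(2R,3S)-3-[3,4,5-tris(benzyloxy)-2-{(2R,3S,4S)-3,7-bis(benzyloxy)-2-[3,4,5-tris(benzyloxy)phenyl]-3,4-dihydro-2H-chromen-4-yl}phenyl]oxiran-2-yl}methanone | c1ccccc1COc1ccc2c(c1)O[C@H](c1cc(OCc3ccccc3)c(OCc3ccccc3)c(OCc3ccccc3)c1)[C@@H](OCc1ccccc1)[C@@H]2c1c([C@@H]2O[C@H]2C(=O)c2ccc(OCc3ccccc3)cc2OCOC)cc(OCc2ccccc2)c(OCc2ccccc2)c1OCc1ccccc1
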